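**Retrosynthetic overview**
- The target is two 3,6-dibromocatechol rings joined by a CH2 at C4 of each, with a fifth bromine on one of them (ring B). Both rings come from the C2-symmetric arene 1,4-dibromo-2,3-dimethoxybenzene, so no ring is built and each C–H functionalisation of it has only one possible site.
- Key disconnection: the bond between the CH2 carbon and C1 of the tribromo ring B. It is made by an anodic dehydrogenative benzyl–aryl cross-coupling of a ring A toluene (benzylic C–H) with 3,4,6-tribromocatechol (ring C–H); only O-demethylation follows.
- Enabling feature: the CH2 carbon is para to the C4 oxygen of ring A, so a methyl group there is the anodically oxidisable site and its cation is oxygen-stabilised. The ring B carbon it bonds to is para to the C4 hydroxyl and is the only hydrogen-bearing carbon of tribromocatechol.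
- Fragment preparation: ring A by ortho-lithiation/methylation of the arene; ring B by demethylation, then mono-bromination.

Key step: step 4

Remark: the target has no stereocentre or stereoaxis, so no stereocontrol is needed; 1,4-dibromo-2,3-dimethoxybenzene is taken as a catalogue compound.

**Route**

Step 1
Reactants: 1 1,4-dibromo-2,3-dimethoxybenzene
Product: 3 2,5-dibromo-3,4-dimethoxytoluene, via (2,5-dibromo-3,4-dimethoxyphenyl)lithium 2 (not isolated)
Conditions: LDA (1.2 equiv, commercial solution), THF, −78 °C, 1 added to the base; then MeI (3 equiv), −78 °C → rt
Reagents that add atoms: iodomethane, CI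
Why: Bromine-directed ortho-lithiation (LDA removes one of the two symmetry-equivalent ring hydrogens, each ortho to a bromine) followed by SN2 methylation of the aryllithium should give 3, with low temperature and inverse addition suppressing aryne formation and halogen dance.

Step 2
Reactants: 1 1,4-dibromo-2,3-dimethoxybenzene
Product: 4 3,6-dibromobenzene-1,2-diol
Conditions: BBr3 (2.5 equiv), CH2Cl2, −78 °C → rt; then ice-water
Reagents that add atoms: none
Why: Lewis-acid cleavage of aryl methyl ethers: BBr3 coordinates each methoxy oxygen, bromide attacks the methyl carbon by SN2, and the aryl borate is hydrolysed on work-up, while aryl C–Br bonds are inert.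

Step 3
Reactants: 4 3,6-dibromobenzene-1,2-diol
Product: 5 3,4,6-tribromobenzene-1,2-diol
Conditions: Br2 (1.0 equiv, slow addition), AcOH–CH2Cl2, 0 °C
Reagents that add atoms: bromine, BrBr
Why: Electrophilic aromatic bromination para to a phenolic hydroxyl: the two free positions of 4 are equivalent by symmetry, and the bromine introduced deactivates and shields the remaining one, so one equivalent should stop at the tribromide.

Step 4
Reactants: 3 2,5-dibromo-3,4-dimethoxytoluene; 5 3,4,6-tribromobenzene-1,2-diol
Product: 7 3,4,6-tribromo-5-[(2,5-dibromo-3,4-dimethoxyphenyl)methyl]benzene-1,2-diol, via benzylic hexafluoroisopropyl ether 6 (not isolated)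
Conditions: (i) 3, Bu4NPF6 (0.1 M), HFIP, undivided cell, BDD anode, Pt cathode, constant current, ca. 2.5–3 F/mol, rt; (ii) current off, then 5 (2.5 equiv), TfOH (20 mol%), rt → 40 °C
Reagents that add atoms: none
Why: Anodic electron transfer from 3 gives an arene radical cation that loses a proton from the methyl group para to the C4 methoxy oxygen, and a second electron transfer gives the benzylic cation, which hexafluoroisopropoxide (formed at the cathode together with H2) captures as ether 6, whose electron-poor alkoxy group raises the oxidation potential and stops the oxidation at this level. Triflic acid then re-ionises 6, and the cation is intercepted in a Friedel–Crafts substitution by the only hydrogen-bearing ring carbon of 5, which lies para to a free hydroxyl; loss of a proton gives 7 and returns HFIP. The closest known reaction type is the anodic dehydrogenative benzyl–aryl cross-coupling of 4-methylanisoles through benzylic HFIP ethers that are arylated on acid activation. No ring is closed and no stereocentre is formed. The step needs benzylic rather than nuclear oxidation (secured by the methyl para to oxygen and by the single, hindered ring C–H of 3), C- rather than O-benzylation at one site (5 has one free carbon, and aryl benzyl ethers revert under the acid), and cross- rather than self-benzylation (the lone ring C–H of ring A is activated only by methoxy groups twisted out of conjugation by their two ortho neighbours, and 5 is in excess). The catechol is added only after the current is switched off, so it never meets the anode, and the platinum cathode keeps the cathode process at proton reduction so that C–Br bonds are not cleaved.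

Step 5
Reactants: 7 3,4,6-tribromo-5-[(2,5-dibromo-3,4-dimethoxyphenyl)methyl]benzene-1,2-diol
Product: 8 3,4,6-tribromo-5-[(2,5-dibromo-3,4-dihydroxyphenyl)methyl]benzene-1,2-diol (CNP0260137.0)
Conditions: BBr3 (5 equiv), CH2Cl2, −78 °C → rt; then ice-water
Reagents that add atoms: none
Why: BBr3 ether cleavage as in step 2, with extra reagent to allow for the two free hydroxyls of ring B; the diarylmethane CH2 and the five C–Br bonds should survive, and no stereocentre is involved.

**Compound list**
1 | 1,4-dibromo-2,3-dimethoxybenzene | COc1c(Br)ccc(Br)c1OC | starting material
2 | (2,5-dibromo-3,4-dimethoxyphenyl)lithium | [Li]c1cc(Br)c(OC)c(OC)c1Br | intermediate (not isolated)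
3 | 2,5-dibromo-3,4-dimethoxytoluene (1,4-dibromo-2,3-dimethoxy-5-methylbenzene) | Cc1cc(Br)c(OC)c(OC)c1Br | intermediate
4 | 3,6-dibromobenzene-1,2-diol | Oc1c(Br)ccc(Br)c1O | intermediate
5 | 3,4,6-tribromobenzene-1,2-diol | Oc1c(Br)cc(Br)c(Br)c1O | intermediate
6 | 1,4-dibromo-5-{[(1,1,1,3,3,3-hexafluoropropan-2-yl)oxy]methyl}-2,3-dimethoxybenzene | COc1c(OC)c(Br)c(COC(C(F)(F)F)C(F)(F)F)cc1Br | intermediate (not isolated)
7 | 3,4,6-tribromo-5-[(2,5-dibromo-3,4-dimethoxyphenyl)methyl]benzene-1,2-diol | COc1c(Br)cc(Cc2c(Br)c(O)c(O)c(Br)c2Br)c(Br)c1OC | intermediate
8 | 3,4,6-tribromo-5-[(2,5-dibromo-3,4-dihydroxyphenyl)methyl]benzene-1,2-diol | Oc1c(Br)cc(Cc2c(Br)c(O)c(O)c(Br)c2Br)c(Br)c1O | target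

**Step count and risks**
Total step count: 5. Longest linear sequence: 4 (steps 2, 3, 4, 5).

Steps most likely to fail:

1. Step 4. The radical cation of the electron-poor, doubly brominated toluene may form sluggishly or react unselectively (over-oxidation, benzyl dimerisation). The hexafluoroisopropyl ether may also ionise slowly, so that self-benzylation of ring A or acid-induced bromine migration competes with the cross-coupling. The fallback sets out from 3 and comes back at 7. Radical Wohl–Ziegler bromination of 3 (NBS, AIBN cat., PhCF3, 80 °C) should give 1,4-dibromo-5-(bromomethyl)-2,3-dimethoxybenzene F1. F1 is then used in a conventional Lewis-acid Friedel–Crafts benzylation of 5 (2.5 equiv 5, ZnBr2 cat., CH2Cl2–HFIP, rt) to give 7.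

2. Step 1. The ortho-bromo aryllithium may lose LiBr to an aryne, or exchange bromine with unreacted 1 (halogen dance) before it is methylated, which would scramble the substitution pattern. The fallback sets out from 1 and comes back at 3, introducing the carbon by electrophilic substitution instead of deprotonation. Blanc chloromethylation of 1 (paraformaldehyde, HCl, ZnCl2, AcOH, 60 °C; the two free positions are equivalent) should give 1,4-dibromo-5-(chloromethyl)-2,3-dimethoxybenzene F2. Hydride displacement of the benzylic chloride (LiEt3BH, THF, 0 °C) then gives 3.

3. Step 3. Bromination may run on to the tetrabromide, or bromine may oxidise the free catechol to its o-quinone. The fallback sets out from 1 and comes back at 5, reversing the order of deprotection and bromination. Iron-catalysed bromination of the methyl ether 1 (Br2 1.1 equiv, Fe powder cat., CH2Cl2, rt) should give 1,2,5-tribromo-3,4-dimethoxybenzene F3, whose ether oxygens cannot be oxidised. BBr3 demethylation (CH2Cl2, −78 °C → rt, then water) then gives 5.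

Further compounds
F1 | step 4 | 1,4-dibromo-5-(bromomethyl)-2,3-dimethoxybenzene | COc1c(OC)c(Br)c(CBr)cc1Br
F2 | step 1 | 1,4-dibromo-5-(chloromethyl)-2,3-dimethoxybenzene | COc1c(OC)c(Br)c(CCl)cc1Br
F3 | step 3 | 1,2,5-tribromo-3,4-dimethoxybenzene | COc1c(OC)c(Br)c(Br)cc1Br
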